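**The pitfall.** The trap was to read Tuesday's run as a test of substrate alone: loading is counted on the starting material, so against the flask, at the same equivalents, Tuesday's doubled charge doubled the spent carrier and the salt as well.

in all of them: spent carrier 17 mol%
- Monday's: starting material 0.13 M; salt in the second phase 2 equiv; protic impurity 2.6 mM; run made earlier
- Saturday's: starting material 0.13 M; salt in the second phase 4.5 equiv; protic impurity 2.6 mM; run made earlier
- Tuesday's: starting material 0.26 M; salt in the second phase 3 equiv; protic impurity 2.6 mM; run made earlier
- flask: starting material 0.13 M; salt in the second phase 3.00 equiv; protic impurity 2.60 mM; volume of the second phase over the first 0.50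

| run | time / h | product / % |
|---|---|---|
| Monday's | 1.33 | 5.3 |
| Monday's | 4.00 | 12.0 |
| Monday's | 6.00 | 19.5 |
| Monday's | 10.0 | 28.5 |
| Monday's | 15.0 | 40.4 |
| Monday's | 20.0 | 46.9 |
| Monday's | 25.0 | 52.8 |
| Saturday's | 2.00 | 6.2 |
| Saturday's | 3.00 | 12.5 |
| Saturday's | 4.00 | 14.2 |
| Saturday's | 6.00 | 20.2 |
| Saturday's | 10.0 | 31.5 |
| Saturday's | 15.0 | 41.0 |
| Saturday's | 25.0 | 57.6 |
| Tuesday's | 2.00 | 9.2 |
| Tuesday's | 6.00 | 27.3 |
| Tuesday's | 12.0 | 48.6 |
| Tuesday's | 15.0 | 55.3 |
| Tuesday's | 25.0 | 73.6 |

(readings scatter by 1 percentage point)

- apparent order in spent carrier when 10% of the starting material are converted (percent change of the rate of making product for one percent more spent carrier charged)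
- apparent order in salt in the second phase when 10% of the starting material are converted (percent change of the rate of making product for one percent more salt in the second phase charged)

- in the second phase: salt in the second phase, spent salt in the second phase; everything else is in the first
- charges count per volume of the first phase; a concentration in a rate is the amount of a species over the volume of its own phase; every rate counts per litre of the first phase
- steps under discussion: spent carrier + salt in the second phase <-> fresh carrier + spent salt in the second phase; starting material + fresh carrier -> product + spent carrier; starting material + protic impurity -> quenched substrate; 2 fresh carrier <-> resting dimer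
- the earlier runs hold the two phases in the same ratio of volumes as the flask asked about

**Two levers.** For each run I took the logarithm of the inverse unconverted fraction over time, a pseudo-first-order constant, at 15.0 h, a reading all three runs share: Monday gave 0.0345 /h, Saturday 0.0352 /h and Tuesday 0.0537 /h. Monday against Saturday changes the salt with the carrier held, so the log slope between them read 0.0239, a reading that rests on a gap of 0.6 percentage points in product against a scatter of 1 point, and which set the constant at 3.00 equiv to 0.0348 /h. Tuesday against that constant doubles carrier and salt together and, with the protic impurity charged as before, halves the impurity's share of the starting material, which I set aside, so subtracting the salt slope left 0.600, and this reading I carried as the carrier lever, the percent change of the constant for one percent more carrier charged.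

**The ladder.** On the first rung I assumed that resting dimer, the likely resting state, stays in balance with fresh carrier at each moment. Next, the protic impurity in the flask can take 2.00% of the starting material. Then I took the exchange with salt to keep ahead of turnover, given so flat a salt slope. On the last rung the starting material of the flask goes, on about 28.7 h.

**Both ends.** With the pool of fresh carrier and resting dimer wholly free, the lever is one; wholly dimer, it is one half. The balance joins these ends: while the pool follows the charge, the lever is one over two minus the free share, the fraction of that pool that is fresh carrier. My lever therefore read a free share of 0.333, and I carried both readings, taken at 15.0 h, over to 10% conversion in the flask, committing to 0.600 in carrier and 0.0239 in salt.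

**The result.** The forecast gave 0.55 and 0.12, calling the carrier figure “the signature of a resting dimer holding most of the fresh carrier”; the flask gave 0.59 in carrier and 0.094 in salt.

    spent carrier + salt in the second phase ⇌ fresh carrier + spent salt in the second phase (K = 0.190, k = 0.00560 /M/s)
    starting material + fresh carrier → product + spent carrier (k = 0.00150 /M/s)
    starting material + protic impurity → quenched substrate (k = 0.0300 /M/s)
    2 fresh carrier ⇌ resting dimer, settled at all times (K = 120 /M)

**Held-down order.** The flask at 3.00 h, just after the 2.25 h of the question, held 31.4% of its carrier as fresh carrier, 52.4% as resting dimer and 16.1% spent, a free share of 0.375, which the rule turns into 0.615, beside my lever of 0.600 and the order of 0.59. The tying up of fresh carrier as resting dimer pulls that order down: in the run of this flask with that step taken away, the order rose to 0.86.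

The readings were generated by integration on assumed constants; scatter was added.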